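**Retrosynthetic overview** (flavone numbering O1, C2 to C8a is used for the ring atoms of all intermediates)
- Target 15 ⇐ 7-O-methylation of diol 14 ⇐ loss of the C6 carboxyl group from resorcylate 12.
- 12 ⇐ ring A, closed last by forming C8–C8a and C5–C6 between pyranone ester 9 (ring C with O1, C8a and the C5 carbon in place) and the dilithium 1,3-dianion 10 of ketoester 1.
- 9 ⇐ ring C, closed first through O1–C8a from ketene dithioacetal 8 ⇐ diketoester 4 + CS2 + MeI; 4 ⇐ C2–C3 acylation of the sodium lithium 1,3-dianion 3 of ketoester 1 by ester 2 (ring B is bought).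
- Feature: ring A is 1,3-dioxygenated, with C8(OMe)–C7(O)–C6(H) equal to C4–C3–C2 of a 4-methoxyacetoacetate, and C3(OMe)–C4(=O)–C4a–C5(O) of ring C is the same unit again. Both come from 1, and because C8a carries O1 before ring A is made, only the 5,7,8 pattern can arise.

Key step: step 3

Remark: the 1,3-dianion of 1 is generated twice, each time fresh. For the ester acylation of step 1 it is the sodium lithium salt 3 (NaH, then n-BuLi, the amine-free protocol usual for this acylation). For step 3 it is the dilithium salt 10, made with a purchased solution of LiN(iPr)2, so that no alkyllithium is present beside the methylsulfanyl pyranone. Compounds 4, 7, 8 and 11 carry one enolisable methine carbon and are used as racemic or enol mixtures; that carbon becomes sp2, and the target has no stereocenter.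

**Step 1**
Reactants: 1 methyl 4-methoxy-3-oxobutanoate (2 equiv); 2 methyl 2,4-dimethoxybenzoate
Product: 4 methyl 5-(2,4-dimethoxyphenyl)-4-methoxy-3,5-dioxopentanoate, via sodium lithium dianion 3 (not isolated)
Conditions: NaH (2 equiv), THF, 0 °C; n-BuLi (2 equiv), 0 °C; then 2 (1 equiv), 0 to 20 °C; 1 M HCl
Reagents that add atoms: none
Why: Claisen-type γ-acylation of a β-ketoester 1,3-dianion by an ester (Huckin–Weiler acylation): the terminal carbanion is the most nucleophilic site, and the second equivalent of 3 deprotonates the more acidic tricarbonyl product as it forms, which protects it from a second addition.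

**Step 2**
Reactants: 4 methyl 5-(2,4-dimethoxyphenyl)-4-methoxy-3,5-dioxopentanoate; 5 carbon disulfide; 6 methyl iodide
Product: 9 methyl 6-(2,4-dimethoxyphenyl)-5-methoxy-2-(methylsulfanyl)-4-oxo-4H-pyran-3-carboxylate, via dipotassium ene-dithiolate 7 (not isolated), via ketene dithioacetal 8 (not isolated)
Conditions: K2CO3 (3 equiv), CS2, DMF, 0 °C; MeI (2.0 equiv), 0 to 20 °C; then 40 °C; aqueous work-up
Reagents that add atoms: carbon disulfide S=C=S; methyl iodide CI
Why: α-Oxoketene dithioacetal formation from an active methylene compound, CS2 and MeI, followed by intramolecular vinylic substitution by the enol oxygen of the aryl ketone (the closure that gives 2-(methylsulfanyl)chromones from o-hydroxyaryl ketene dithioacetals): only the methylene between ketone and ester (C4a) has the two hydrogens needed to reach dithiolate 7, a CS2 adduct at the methine carbon has no second hydrogen to lose and should revert before MeI is added, the two equivalents of MeI are consumed by sulfur before a diketone enolate can meet them, and the 6-membered O-closure with loss of methanethiolate should give the pyranone.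

**Step 3**
Reactants: 9 methyl 6-(2,4-dimethoxyphenyl)-5-methoxy-2-(methylsulfanyl)-4-oxo-4H-pyran-3-carboxylate; 1 methyl 4-methoxy-3-oxobutanoate (2 equiv)
Product: 12 methyl 2-(2,4-dimethoxyphenyl)-5,7-dihydroxy-3,8-dimethoxy-4-oxo-4H-chromene-6-carboxylate, via dilithium dianion 10 (not isolated), via pyranyl ketoester 11 (not isolated)
Conditions: LiN(iPr)2 (4 equiv), THF, −78 to 0 °C; then 9, −78 to 20 °C; 1 M HCl
Reagents that add atoms: none
Why: Proposed new method: the methoxy-bearing terminal carbon of dianion 10, its most nucleophilic site, should add to C8a of 9, which is β to both the C4 ketone and the C5 ester and carries the methylsulfanyl leaving group, and the adduct should expel methanethiolate to give 11 (vinylic addition–elimination; should O1 leave first, the open enolate can add back and displace sulfur). The β-ketoester enolate that remains at C6 is held beside the C5 ester by the C4a=C8a double bond and should close ring A by a Dieckmann-type C-acylation, 6-(enolexo)-exo-trig, after which loss of methoxide and enolisation to the resorcinol make the sequence irreversible. The closest known reaction type is the (3+3) benzannulation of α-oxoketene dithioacetals and β-methylsulfanyl enones with 1,3-dicarbonyl dianions or their bis(silyl enol ethers), together with the Claisen cyclisation of 3,5-dioxo ester chains to resorcinols; a 2-(methylsulfanyl)-4-pyranone-3-carboxylate has not been shown as the acceptor. No stereocenter results, since the methine carbon C8 of 11 becomes aromatic. The step needs attack at C8a and not at the ester carbonyl or at C2: C8a is doubly activated and holds the only good leaving group, the ester carbonyl is flanked on both sides, C2 is screened by the aryl and methoxy groups, and 9 has no hydrogen acidic enough to quench the dianion. Since O1 is bonded to C8a before ring A exists, only the 5,7,8-oxygenation pattern can form.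

**Step 4**
Reactants: 12 methyl 2-(2,4-dimethoxyphenyl)-5,7-dihydroxy-3,8-dimethoxy-4-oxo-4H-chromene-6-carboxylate
Product: 14 2-(2,4-dimethoxyphenyl)-5,7-dihydroxy-3,8-dimethoxy-4H-chromen-4-one, via carboxylic acid 13 (not isolated)
Conditions: LiI, pyridine, reflux; 1 M HCl; then DMF, 120 °C
Reagents that add atoms: none
Why: Nucleophilic (SN2) demethylation of the hindered, doubly hydrogen-bonded ester by iodide should spare the aryl methyl ethers and avoids hydroxide, and the 2,6-dihydroxybenzoic acid 13 should then undergo protodecarboxylation on heating because C6 is ortho to both hydroxyls and para to O1 and is readily protonated.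

**Step 5**
Reactants: 14 2-(2,4-dimethoxyphenyl)-5,7-dihydroxy-3,8-dimethoxy-4H-chromen-4-one; 6 methyl iodide
Product: 15 2-(2,4-dimethoxyphenyl)-5-hydroxy-3,7,8-trimethoxy-4H-chromen-4-one (5-hydroxy-3,7,8,2',4'-pentamethoxyflavone)
Conditions: MeI (1.05 equiv), K2CO3, acetone, reflux
Reagents that add atoms: methyl iodide CI
Why: Williamson O-methylation limited to one equivalent of MeI: the 7-hydroxyl is the more acidic, unchelated phenol, whereas the 5-hydroxyl is held in a hydrogen bond to the C4 carbonyl and is the classical unreactive site of 5,7-dihydroxyflavones.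

**Compound list**
1 | methyl 4-methoxy-3-oxobutanoate (methyl 4-methoxyacetoacetate) | COCC(=O)CC(=O)OC | starting material
2 | methyl 2,4-dimethoxybenzoate | COC(=O)c1ccc(OC)cc1OC | starting material
3 | sodium lithium 1,3-dianion of methyl 4-methoxy-3-oxobutanoate (deprotonated at C2 and C4) | [Na+].[Li+].CO[CH-]C(=O)[CH-]C(=O)OC | intermediate
4 | methyl 5-(2,4-dimethoxyphenyl)-4-methoxy-3,5-dioxopentanoate (racemic, enolisable) | COC(=O)CC(=O)C(OC)C(=O)c1ccc(OC)cc1OC | intermediate
5 | carbon disulfide | S=C=S | starting material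
6 | methyl iodide (iodomethane) | CI | starting material
7 | dipotassium 5-(2,4-dimethoxyphenyl)-4-methoxy-2-(methoxycarbonyl)-3,5-dioxopent-1-ene-1,1-bis(thiolate) | [K+].[K+].COC(=O)C(=C([S-])[S-])C(=O)C(OC)C(=O)c1ccc(OC)cc1OC | intermediate
8 | methyl 2-[bis(methylsulfanyl)methylidene]-5-(2,4-dimethoxyphenyl)-4-methoxy-3,5-dioxopentanoate | COC(=O)C(=C(SC)SC)C(=O)C(OC)C(=O)c1ccc(OC)cc1OC | intermediate
9 | methyl 6-(2,4-dimethoxyphenyl)-5-methoxy-2-(methylsulfanyl)-4-oxo-4H-pyran-3-carboxylate | COC(=O)c1c(SC)oc(-c2ccc(OC)cc2OC)c(OC)c1=O | intermediate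
10 | dilithium 1,3-dianion of methyl 4-methoxy-3-oxobutanoate (deprotonated at C2 and C4) | [Li+].[Li+].CO[CH-]C(=O)[CH-]C(=O)OC | intermediate
11 | methyl 6-(2,4-dimethoxyphenyl)-5-methoxy-2-(1,4-dimethoxy-2,4-dioxobutyl)-4-oxo-4H-pyran-3-carboxylate | COC(=O)CC(=O)C(OC)c1oc(-c2ccc(OC)cc2OC)c(OC)c(=O)c1C(=O)OC | intermediate
12 | methyl 2-(2,4-dimethoxyphenyl)-5,7-dihydroxy-3,8-dimethoxy-4-oxo-4H-chromene-6-carboxylate | COC(=O)c1c(O)c(OC)c2oc(-c3ccc(OC)cc3OC)c(OC)c(=O)c2c1O | intermediate
13 | 2-(2,4-dimethoxyphenyl)-5,7-dihydroxy-3,8-dimethoxy-4-oxo-4H-chromene-6-carboxylic acid | OC(=O)c1c(O)c(OC)c2oc(-c3ccc(OC)cc3OC)c(OC)c(=O)c2c1O | intermediate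
14 | 2-(2,4-dimethoxyphenyl)-5,7-dihydroxy-3,8-dimethoxy-4H-chromen-4-one | COc1ccc(-c2oc3c(OC)c(O)cc(O)c3c(=O)c2OC)c(OC)c1 | intermediate
15 | 2-(2,4-dimethoxyphenyl)-5-hydroxy-3,7,8-trimethoxy-4H-chromen-4-one | COc1ccc(-c2oc3c(OC)c(OC)cc(O)c3c(=O)c2OC)c(OC)c1 | target

**Total step count:** 5
**Longest linear sequence:** 5 steps (1 and 2 → 4 → 9 → 12 → 14 → 15)

**Steps most likely to fail**

1. Step 3 (the proposed annulation). The hard dianion may add to the ester carbonyl or to C2 and open ring C irreversibly, or the C7 enolate oxygen of 11 may be acylated (lactone closure) in place of C6. The fallback uses known chemistry with ring A bought and ring C closed last; it sets out from ester 2 and comes back to the route at target 15.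
   - Purchased 1,2,3,5-tetramethoxybenzene is acylated with methoxyacetyl chloride and AlCl3 (CH2Cl2, 0 to 20 °C) to 2-methoxy-1-(2,3,4,6-tetramethoxyphenyl)ethan-1-one F1. In the same pot this should lose the flanked ortho methyl group, the usual site of AlCl3 cleavage in such ketones, to give 1-(2-hydroxy-3,4,6-trimethoxyphenyl)-2-methoxyethan-1-one F2.
   - Ester 2 is saponified (NaOH, aqueous MeOH) to 2,4-dimethoxybenzoic acid F3 and converted with SOCl2 into 2,4-dimethoxybenzoyl chloride F4.
   - O-Aroylation of F2 with F4 in pyridine should give 2-(2-methoxyacetyl)-3,5,6-trimethoxyphenyl 2,4-dimethoxybenzoate F5.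
   - Baker–Venkataraman rearrangement (KOH, pyridine, 50 °C) should give 1-(2,4-dimethoxyphenyl)-3-(2-hydroxy-3,4,6-trimethoxyphenyl)-2-methoxypropane-1,3-dione F6.
   - Cyclodehydration (catalytic H2SO4, AcOH, 100 °C) should give 2-(2,4-dimethoxyphenyl)-3,5,7,8-tetramethoxy-4H-chromen-4-one F7.
   - BCl3 (CH2Cl2, −20 to 0 °C) should remove only the 5-methyl group, which is peri to the C4 carbonyl, to give 15.

2. Step 2 (ring C). Diketoester 4 may close onto its own ester (pyran-2-one formation) before CS2 is taken up, CS2 or MeI may be captured at the more acidic methine carbon, or a thiolate of 7 may close onto the aryl ketone before it is methylated. The fallback reverses the order so that the 1,3-diketone never meets CS2 or MeI; it sets out from 1 (with 5 and 6) and comes back at 8.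
   - Ketoester 1 alone, which has a single acidic site, is converted with K2CO3, CS2 and MeI in DMF into methyl 2-[bis(methylsulfanyl)methylidene]-4-methoxy-3-oxobutanoate F8.
   - LiN(SiMe3)2 (THF, −78 °C) deprotonates the methoxymethyl carbon to lithium 3-[bis(methylsulfanyl)methylidene]-1,4-dimethoxy-4-oxobut-1-en-2-olate F9.
   - F9 adds to purchased 2,4-dimethoxybenzaldehyde and a cold AcOH quench should give methyl 2-[bis(methylsulfanyl)methylidene]-5-(2,4-dimethoxyphenyl)-5-hydroxy-4-methoxy-3-oxopentanoate F10.
   - Dess–Martin periodinane (CH2Cl2, 20 °C) oxidises the benzylic alcohol to 8.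
   - Compound 8 is closed to 9 with catalytic TsOH in toluene at 80 °C; acid favours attack at the protonated dithioacetal carbon over the ester.

3. Step 4 (removal of the C6 ester). Dealkylation of the chelated, hindered methyl ester may stall, or an aryl methyl ether may be lost at the temperature needed to force it. The fallback installs an ester that is cleaved under neutral conditions by a different mechanism; it sets out from 1 and 9 and comes back at acid 13.
   - Ketoester 1 is transesterified with allyl alcohol (catalytic DMAP, toluene, reflux, methanol distilled off) to allyl 4-methoxy-3-oxobutanoate F11.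
   - LiN(iPr)2 in THF converts it into allyl 4-methoxy-3-oxobutanoate dilithium 1,3-dianion F12.
   - F12 is annulated onto 9 as in step 3, through methyl 6-(2,4-dimethoxyphenyl)-5-methoxy-2-[1-methoxy-2,4-dioxo-4-(prop-2-en-1-yloxy)butyl]-4-oxo-4H-pyran-3-carboxylate F13, to allyl 2-(2,4-dimethoxyphenyl)-5,7-dihydroxy-3,8-dimethoxy-4-oxo-4H-chromene-6-carboxylate F14.
   - Catalytic Pd(PPh3)4 (zerovalent palladium) with morpholine in THF at 20 °C should transfer the allyl group to the amine and deliver 13.

**Further compounds**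
F1 | step 3 | 2-methoxy-1-(2,3,4,6-tetramethoxyphenyl)ethan-1-one | COCC(=O)c1c(OC)c(OC)c(OC)cc1OC
F2 | step 3 | 1-(2-hydroxy-3,4,6-trimethoxyphenyl)-2-methoxyethan-1-one | COCC(=O)c1c(O)c(OC)c(OC)cc1OC
F3 | step 3 | 2,4-dimethoxybenzoic acid | COc1ccc(C(=O)O)c(OC)c1
F4 | step 3 | 2,4-dimethoxybenzoyl chloride | COc1ccc(C(=O)Cl)c(OC)c1
F5 | step 3 | 2-(2-methoxyacetyl)-3,5,6-trimethoxyphenyl 2,4-dimethoxybenzoate | COCC(=O)c1c(OC(=O)c2ccc(OC)cc2OC)c(OC)c(OC)cc1OC
F6 | step 3 | 1-(2,4-dimethoxyphenyl)-3-(2-hydroxy-3,4,6-trimethoxyphenyl)-2-methoxypropane-1,3-dione | COC(C(=O)c1ccc(OC)cc1OC)C(=O)c1c(O)c(OC)c(OC)cc1OC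
F7 | step 3 | 2-(2,4-dimethoxyphenyl)-3,5,7,8-tetramethoxy-4H-chromen-4-one | COc1ccc(-c2oc3c(OC)c(OC)cc(OC)c3c(=O)c2OC)c(OC)c1
F8 | step 2 | methyl 2-[bis(methylsulfanyl)methylidene]-4-methoxy-3-oxobutanoate | COCC(=O)C(=C(SC)SC)C(=O)OC
F9 | step 2 | lithium 3-[bis(methylsulfanyl)methylidene]-1,4-dimethoxy-4-oxobut-1-en-2-olate | [Li+].COC=C([O-])C(=C(SC)SC)C(=O)OC
F10 | step 2 | methyl 2-[bis(methylsulfanyl)methylidene]-5-(2,4-dimethoxyphenyl)-5-hydroxy-4-methoxy-3-oxopentanoate | COC(=O)C(=C(SC)SC)C(=O)C(OC)C(O)c1ccc(OC)cc1OC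
F11 | step 4 | allyl 4-methoxy-3-oxobutanoate | COCC(=O)CC(=O)OCC=C
F12 | step 4 | allyl 4-methoxy-3-oxobutanoate dilithium 1,3-dianion | [Li+].[Li+].CO[CH-]C(=O)[CH-]C(=O)OCC=C
F13 | step 4 | methyl 6-(2,4-dimethoxyphenyl)-5-methoxy-2-[1-methoxy-2,4-dioxo-4-(prop-2-en-1-yloxy)butyl]-4-oxo-4H-pyran-3-carboxylate | C=CCOC(=O)CC(=O)C(OC)c1oc(-c2ccc(OC)cc2OC)c(OC)c(=O)c1C(=O)OC
F14 | step 4 | allyl 2-(2,4-dimethoxyphenyl)-5,7-dihydroxy-3,8-dimethoxy-4-oxo-4H-chromene-6-carboxylate | C=CCOC(=O)c1c(O)c(OC)c2oc(-c3ccc(OC)cc3OC)c(OC)c(=O)c2c1O
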